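**Retrosynthetic overview**
1. Target ⇐ 3-O-acetylation, 5-O-desilylation and hydrogenolysis of the two ring B benzyl ethers of a protected (2R,3R)-dihydroflavonol.
2. Ring C, the only ring that is made (rings A and B are bought), ⇐ C2–C3 bond by an enantioselective Norrish–Yang photocyclisation of an aryl glyoxal whose ring A carries, ortho to the C(=O)–CHO group, the benzylic ether of ring B.
3. Enabling feature: the C4 ketone and the C3 carbinol of ring C are a masked 1,2-dicarbonyl, and C2–H is a benzylic, O1-bound hydrogen that sits 1,7 to the aldehyde (C3) oxygen across C4, C4a, C8a and O1. Hydrogen transfer and recombination of the 1,6-biradical create the C2–C3 bond, the C3 hydroxyl and both stereocentres in one operation.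
4. Aryl glyoxal ⇐ SeO2 oxidation of the acetophenone and drying of the hydrate ⇐ O-silylation and mono-O-alkylation of 2',6'-dihydroxy-4'-methoxyacetophenone with 3,4-bis(benzyloxy)benzyl chloride.

Key step: step 4

Assumption: 2',6'-dihydroxy-4'-methoxyacetophenone and 3,4-bis(benzyloxy)benzyl chloride are taken as commercial starting materials.
Assumption: the sense of induction of the chiral phosphoric acid in step 4 cannot be read from a precedent on this substrate class; the enantiomer of the acid that favours the (2R,3R) series is assigned by the first run.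

**Step 1**
Reactants: 1 1-(2,6-dihydroxy-4-methoxyphenyl)ethan-1-one; 2 1,2-bis(benzyloxy)-4-(chloromethyl)benzene
Product: 3 1-[2-{[3,4-bis(benzyloxy)phenyl]methoxy}-6-hydroxy-4-methoxyphenyl]ethan-1-one
Conditions: 2 (1.0 equiv), K2CO3 (1.2 equiv), NaI (0.1 equiv), acetone, 56 °C
Reagents that add atoms: none
Why: Williamson ether synthesis in which the two phenols of 1 are equivalent and, after the first O-alkylation, the remaining phenol is held in a hydrogen bond to the ketone and should not react further, so that the mono-ether results; no stereocentre is formed.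

**Step 2**
Reactants: 3 1-[2-{[3,4-bis(benzyloxy)phenyl]methoxy}-6-hydroxy-4-methoxyphenyl]ethan-1-one
Product: 4 1-[2-{[3,4-bis(benzyloxy)phenyl]methoxy}-4-methoxy-6-(triisopropylsilyloxy)phenyl]ethan-1-one
Conditions: triisopropylsilyl trifluoromethanesulfonate (1.1 equiv), 2,6-lutidine (2 equiv), CH2Cl2, −78 to 0 °C
Reagents that add atoms: triisopropylsilyl trifluoromethanesulfonate CC(C)[Si](OS(=O)(=O)C(F)(F)F)(C(C)C)C(C)C
Why: Silylation of the chelated, hindered phenol with a silyl triflate and a hindered base (a small excess only, so that the methyl ketone is not turned into its silyl enol ether); the triisopropylsilyl ether has no C–H bond alpha to the oxygen that could act as a rival hydrogen donor in step 4, prevents quenching of the excited dicarbonyl by the phenol and should outlast step 3.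

**Step 3**
Reactants: 4 1-[2-{[3,4-bis(benzyloxy)phenyl]methoxy}-4-methoxy-6-(triisopropylsilyloxy)phenyl]ethan-1-one
Product: 6 2-[2-{[3,4-bis(benzyloxy)phenyl]methoxy}-4-methoxy-6-(triisopropylsilyloxy)phenyl]-2-oxoacetaldehyde (anhydrous aryl glyoxal), via aryl glyoxal hydrate 5 (not isolated)
Conditions: SeO2 (1.5 equiv), 1,4-dioxane/H2O 20:1, 90 °C; filtration through Celite; then PhMe, Dean–Stark trap, 110 °C; kept under Ar over 4 Å molecular sieves and used at once
Reagents that add atoms: selenium dioxide O=[Se]=O; water O
Why: Riley oxidation of the aryl methyl ketone, the only enolisable position, by SeO2 gives the alpha-keto aldehyde, which rests as its gem-diol 5 in the wet solvent and is returned to the free aldehyde 6 by azeotropic removal of water, the usual way of drying aryl glyoxal hydrates; no stereocentre is formed.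

**Step 4**
Reactants: 6 2-[2-{[3,4-bis(benzyloxy)phenyl]methoxy}-4-methoxy-6-(triisopropylsilyloxy)phenyl]-2-oxoacetaldehyde (anhydrous aryl glyoxal)
Product: 7 (2R,3R)-2-[3,4-bis(benzyloxy)phenyl]-3-hydroxy-7-methoxy-5-(triisopropylsilyloxy)-2,3-dihydro-4H-chromen-4-one
Conditions: 3,3'-bis(2,4,6-triisopropylphenyl)-1,1'-binaphthyl-2,2'-diyl hydrogen phosphate (1.0 equiv, recovered) as a single enantiomer chosen to give (2R,3R)-7, dry PhF (0.02 M), degassed by freeze–pump–thaw, 440 nm LEDs, −30 °C
Reagents that add atoms: none
Why: Proposed new method: excitation of the n→π* band of the 1,2-dicarbonyl unit of 6 and intersystem crossing give a triplet whose aldehyde oxygen takes a hydrogen from the benzylic O–CH2 group through an eight-membered transition state (1,7-hydrogen transfer), and the resulting 1,6-biradical (alpha-aryloxybenzyl radical at C2, hydroxy-substituted radical at C3 conjugated with the C4 carbonyl) recombines after spin inversion to the C2–C3 bond. The closest known reaction types are the uncatalysed, racemic Norrish–Yang photocyclisation of 1-(2-alkylaryl)- and 1-(2-alkoxyaryl)-1,2-diketones, in which the distal carbonyl oxygen abstracts and 2-hydroxyindan-1-ones or 3-hydroxychroman-4-ones result, and the control by chiral phosphoric acids of radical–radical couplings of ketyl radicals made from 1,2-dicarbonyl compounds under photoredox conditions; new are their combination in one intramolecular event and the use of an aryl glyoxal. Ring C closes by radical–radical recombination within the 1,6-biradical, a six-membered closure at C3 that leaves C4 as the ring ketone. C3 is controlled by the phosphoric acid, which is expected to hold the C3 radical by two hydrogen bonds (P=O to the new C3–OH, P–OH to C4=O) for the nanoseconds the biradical should live and to shield one face with a 2,4,6-triisopropylphenyl arm, and C2 is set relative to C3 by a chair-like closure with the aryl group and the C3 hydroxyl both equatorial (2,3-trans). The step needs hydrogen transfer from the ring B benzylic ether alone and to the aldehyde oxygen alone: the first is secured because the other ortho oxygen carries a silyl group and the remaining benzyl ethers are remote, the second because the C4 carbonyl is twisted out of the plane of ring A by its two ortho substituents and is the oxygen engaged by the acid, whereas abstraction by the C4 oxygen would lead to a five-membered 3-hydroxy-2,3-dihydrobenzofuran through a crowded, fully substituted carbon. Any cis isomer is to be removed by chromatography and not by base, since epimerisation at C3 would feed the wrong enantiomeric series.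

**Step 5**
Reactants: 7 (2R,3R)-2-[3,4-bis(benzyloxy)phenyl]-3-hydroxy-7-methoxy-5-(triisopropylsilyloxy)-2,3-dihydro-4H-chromen-4-one
Product: 8 (2R,3R)-2-[3,4-bis(benzyloxy)phenyl]-7-methoxy-4-oxo-5-(triisopropylsilyloxy)-3,4-dihydro-2H-chromen-3-yl acetate
Conditions: Ac2O (1.5 equiv), pyridine, 4-(dimethylamino)pyridine (5 mol%), CH2Cl2, 0 °C
Reagents that add atoms: acetic anhydride CC(=O)OC(C)=O
Why: Nucleophile-catalysed acylation (acyl transfer through the N-acetylpyridinium ion) of the only free hydroxyl, in which no bond to C2 or C3 is broken and the mild base at 0 °C should not enolise the ketone, so that the (2R,3R) configuration is kept.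

**Step 6**
Reactants: 8 (2R,3R)-2-[3,4-bis(benzyloxy)phenyl]-7-methoxy-4-oxo-5-(triisopropylsilyloxy)-3,4-dihydro-2H-chromen-3-yl acetate
Product: 9 (2R,3R)-2-[3,4-bis(benzyloxy)phenyl]-5-hydroxy-7-methoxy-4-oxo-3,4-dihydro-2H-chromen-3-yl acetate
Conditions: HF·pyridine, pyridine, THF, 0 °C to rt
Reagents that add atoms: none
Why: Fluoride-mediated desilylation of the aryl silyl ether, driven by the Si–F bond and helped by the ortho carbonyl, and run on the acidic side so that the acetate, the benzyl ethers and the enolisable C3–H are left alone.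

**Step 7**
Reactants: 9 (2R,3R)-2-[3,4-bis(benzyloxy)phenyl]-5-hydroxy-7-methoxy-4-oxo-3,4-dihydro-2H-chromen-3-yl acetate
Product: 10 (2R,3R)-2-(3,4-dihydroxyphenyl)-5-hydroxy-7-methoxy-4-oxo-3,4-dihydro-2H-chromen-3-yl acetate (3-O-acetylpadmatin)
Conditions: H2 (1 atm), Pd/C (10 wt%), EtOAc, rt
Reagents that add atoms: none
Why: Hydrogenolysis of the two aryl benzyl ethers on zerovalent palladium under neutral conditions, which should be faster than cleavage of the cyclic benzylic C2–O1 bond and leaves the acetate and both stereocentres untouched.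

**Compound list**
1 | 1-(2,6-dihydroxy-4-methoxyphenyl)ethan-1-one | CC(=O)c1c(O)cc(OC)cc1O | starting material
2 | 1,2-bis(benzyloxy)-4-(chloromethyl)benzene | ClCc1ccc(OCc2ccccc2)c(OCc2ccccc2)c1 | starting material
3 | 1-[2-{[3,4-bis(benzyloxy)phenyl]methoxy}-6-hydroxy-4-methoxyphenyl]ethan-1-one | CC(=O)c1c(O)cc(OC)cc1OCc1ccc(OCc2ccccc2)c(OCc2ccccc2)c1 | intermediate
4 | 1-[2-{[3,4-bis(benzyloxy)phenyl]methoxy}-4-methoxy-6-(triisopropylsilyloxy)phenyl]ethan-1-one | CC(=O)c1c(O[Si](C(C)C)(C(C)C)C(C)C)cc(OC)cc1OCc1ccc(OCc2ccccc2)c(OCc2ccccc2)c1 | intermediate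
5 | 1-[2-{[3,4-bis(benzyloxy)phenyl]methoxy}-4-methoxy-6-(triisopropylsilyloxy)phenyl]-2,2-dihydroxyethan-1-one (aryl glyoxal hydrate, not isolated) | OC(O)C(=O)c1c(O[Si](C(C)C)(C(C)C)C(C)C)cc(OC)cc1OCc1ccc(OCc2ccccc2)c(OCc2ccccc2)c1 | intermediate
6 | 2-[2-{[3,4-bis(benzyloxy)phenyl]methoxy}-4-methoxy-6-(triisopropylsilyloxy)phenyl]-2-oxoacetaldehyde (anhydrous aryl glyoxal) | O=CC(=O)c1c(O[Si](C(C)C)(C(C)C)C(C)C)cc(OC)cc1OCc1ccc(OCc2ccccc2)c(OCc2ccccc2)c1 | intermediate
7 | (2R,3R)-2-[3,4-bis(benzyloxy)phenyl]-3-hydroxy-7-methoxy-5-(triisopropylsilyloxy)-2,3-dihydro-4H-chromen-4-one | COc1cc(O[Si](C(C)C)(C(C)C)C(C)C)c2c(c1)O[C@H](c1ccc(OCc3ccccc3)c(OCc3ccccc3)c1)[C@@H](O)C2=O | intermediate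
8 | (2R,3R)-2-[3,4-bis(benzyloxy)phenyl]-7-methoxy-4-oxo-5-(triisopropylsilyloxy)-3,4-dihydro-2H-chromen-3-yl acetate | COc1cc(O[Si](C(C)C)(C(C)C)C(C)C)c2c(c1)O[C@H](c1ccc(OCc3ccccc3)c(OCc3ccccc3)c1)[C@@H](OC(C)=O)C2=O | intermediate
9 | (2R,3R)-2-[3,4-bis(benzyloxy)phenyl]-5-hydroxy-7-methoxy-4-oxo-3,4-dihydro-2H-chromen-3-yl acetate | COc1cc(O)c2c(c1)O[C@H](c1ccc(OCc3ccccc3)c(OCc3ccccc3)c1)[C@@H](OC(C)=O)C2=O | intermediate
10 | (2R,3R)-2-(3,4-dihydroxyphenyl)-5-hydroxy-7-methoxy-4-oxo-3,4-dihydro-2H-chromen-3-yl acetate (3-O-acetylpadmatin) | COc1cc(O)c2c(c1)O[C@H](c1ccc(O)c(O)c1)[C@@H](OC(C)=O)C2=O | target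

**Step count and risks**
Total step count: 7. Longest linear sequence: 7 steps (1 to 10).

Steps most likely to fail:

1. Step 4 (bears the label "Proposed new method:"). Process at risk: recombination of biradicals that are not bound to the chiral acid, which would erode the facial selectivity at C3; hydrogen transfer to the C4 oxygen with closure to the five-membered ring and photodecarbonylation are secondary risks. Fallback with known chemistry: setting out from 6, the glyoxal is irradiated at 440 nm in degassed benzene at rt without any chiral additive. This uncatalysed Norrish–Yang photocyclisation of a 1-(2-alkoxyaryl)-1,2-dicarbonyl compound should give the racemic trans alcohol, that is 7 together with its enantiomer (2S,3S)-2-[3,4-bis(benzyloxy)phenyl]-3-hydroxy-7-methoxy-5-(triisopropylsilyloxy)-2,3-dihydro-4H-chromen-4-one F1. The two are separated by preparative chromatography on a cellulose tris(3,5-dimethylphenylcarbamate) stationary phase, and the route is rejoined at 7, with at most half of the material carried on.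

2. Step 3. Process at risk: loss of the silyl ether and over-oxidation to the arylglyoxylic acid in hot aqueous selenous acid, and oligomerisation of the free glyoxal during the drying. Fallback: setting out from 4, condensation with N,N-dimethylformamide dimethyl acetal (neat, 100 °C) should give the enaminone (E)-1-[2-{[3,4-bis(benzyloxy)phenyl]methoxy}-4-methoxy-6-(triisopropylsilyloxy)phenyl]-3-(dimethylamino)prop-2-en-1-one F2. Its enamine C=C bond is then cleaved with singlet oxygen (O2, 5,10,15,20-tetraphenylporphyrin, light above 590 nm, CH2Cl2, −78 °C), by dioxetane formation and fragmentation, a known cleavage of enamino ketones to 1,2-dicarbonyl compounds that needs no water and no heat. The route is rejoined at 6, which is taken directly into the irradiation of step 4.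

3. Step 7. Process at risk: hydrogenolytic opening of ring C at the benzylic C2–O1 bond, or reduction of the C4 carbonyl, before both benzyl ethers are removed. Fallback: setting out from 9, the benzyl ethers are removed without hydrogen by BCl3 with pentamethylbenzene as cation scavenger (CH2Cl2, −78 °C), a Lewis acid dealkylation that tolerates esters and ketones. It makes no new intermediate and comes back at 10.

**Further compounds**
F1 | step 4 | (2S,3S)-2-[3,4-bis(benzyloxy)phenyl]-3-hydroxy-7-methoxy-5-(triisopropylsilyloxy)-2,3-dihydro-4H-chromen-4-one | COc1cc(O[Si](C(C)C)(C(C)C)C(C)C)c2c(c1)O[C@@H](c1ccc(OCc3ccccc3)c(OCc3ccccc3)c1)[C@H](O)C2=O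
F2 | step 3 | (E)-1-[2-{[3,4-bis(benzyloxy)phenyl]methoxy}-4-methoxy-6-(triisopropylsilyloxy)phenyl]-3-(dimethylamino)prop-2-en-1-one | CN(C)/C=C/C(=O)c1c(O[Si](C(C)C)(C(C)C)C(C)C)cc(OC)cc1OCc1ccc(OCc2ccccc2)c(OCc2ccccc2)c1
F0 | step 7 | none | none
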